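**Retrosynthetic overview**
- Feature: ring A (N1, C2 bearing CH3, C3 bearing O, C4, C4a, C8a) is a 2-methylpiperidin-3-ol, the fully reduced form of a 2-methylpyridin-3-ol. That pyridine is what a 5-alkoxy-4-methyloxazole gives with an alkene. C8a and C4a are also linked by C8–C7–C6–C5 of ring B, so oxazole C2 and the alkene can sit on one chain.
- Late disconnections: the C3–O ester bond (Mitsunobu, with inversion) and the four C–H bonds at C2, C3, C4a and C8a (syn hydrogenation on the face away from the C5 chain). These lead back to a 5-alkyl-2-methyl-5,6,7,8-tetrahydroquinolin-3-ol.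
- Key disconnection: C4a–C8a and C3–C4, by intramolecular oxazole–alkene [4+2] addition and loss of ethanol. Rings A (aromatic) and B form together in this one step, and ring A is saturated afterwards.
- The acyclic oxazole comes from an N-acylalanine ester. Its acid is cut at C5–C1' by a copper-catalysed asymmetric SN2' alkylation. The electrophile is an allylic bromide made from methyl hex-5-enoate, and the Grignard reagent carries C5' from (R)-2-propyloxirane.

Key step: step 10

Assumption: the antipode of the ferrocenyl diphosphine needed for 5S in step 6 is chosen by analogy with simple (E)-allylic bromides and is checked on the first run. Both antipodes are sold, so the sense of induction is a matter of choice.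

**Step 1**
Reactants: 1 (R)-2-propyloxirane; 2 allylmagnesium bromide
Product: 3 (4R)-oct-7-en-4-ol
Conditions: CuI (10 mol %), THF/Et2O, −30 → 0 °C; then sat. aq NH4Cl
Reagents that add atoms: none
Why: Copper-catalysed SN2 opening of a terminal epoxide by an allyl Grignard reagent takes place at the unsubstituted carbon, so the C–O stereocentre (future C5') is carried over untouched and remains R.

**Step 2**
Reactants: 3 (4R)-oct-7-en-4-ol
Product: 4 [(4R)-oct-7-en-4-yloxy]triisopropylsilane
Conditions: TIPSOTf (1.2 equiv), 2,6-lutidine (1.5 equiv), CH2Cl2, 0 °C → rt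
Reagents that add atoms: triisopropylsilyl trifluoromethanesulfonate, CC(C)[Si](OS(=O)(=O)C(F)(F)F)(C(C)C)C(C)C
Why: Silylation of a secondary alcohol with a silyl triflate and a hindered pyridine base is routine, and triisopropylsilyl is preferred to tert-butyldimethylsilyl because it must outlast hot CF3CO2H in step 10 and, having no arene, the rhodium hydrogenation of step 11.

**Step 3**
Reactants: 4 [(4R)-oct-7-en-4-yloxy]triisopropylsilane
Product: 6 (5R)-5-(triisopropylsilyloxy)octan-1-ol, via B-alkyl-9-BBN adduct 5 (not isolated)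
Conditions: 9-BBN (1.3 equiv), THF, 0 °C → rt; then 3 M NaOH, 30% H2O2, 0 °C → rt
Reagents that add atoms: 9-borabicyclo[3.3.1]nonane, B1C2CCCC1CCC2 (its boron and carbons stay in 5 only); hydrogen peroxide, OO
Why: Brown hydroboration–oxidation with 9-BBN places boron on the terminal carbon of the monosubstituted alkene, and alkaline peroxide replaces it by hydroxyl without touching the silyl ether.

**Step 4**
Reactants: 6 (5R)-5-(triisopropylsilyloxy)octan-1-ol
Product: 7 [(4R)-8-bromooctan-4-yloxy]triisopropylsilane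
Conditions: CBr4 (1.2 equiv), PPh3 (1.25 equiv), CH2Cl2, 0 °C
Reagents that add atoms: carbon tetrabromide, BrC(Br)(Br)Br
Why: The Appel bromination converts the primary alcohol under near-neutral conditions that leave the secondary silyl ether and its stereocentre alone.

**Step 5**
Reactants: 8 methyl hex-5-enoate; 9 (E)-1,4-dibromobut-2-ene (3 equiv)
Product: 10 methyl (E)-7-bromohept-5-enoate
Conditions: second-generation Grubbs catalyst (3 mol %), CH2Cl2, 40 °C
Reagents that add atoms: none
Why: Olefin cross-metathesis between a terminal alkene and an excess of a symmetrical allylic dibromide transfers the BrCH2CH= unit and, being reversible, should favour the E alkene, while the remote ester is a spectator.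

**Step 6**
Reactants: 7 [(4R)-8-bromooctan-4-yloxy]triisopropylsilane; 10 methyl (E)-7-bromohept-5-enoate
Product: 12 methyl (5S,10R)-5-ethenyl-10-(triisopropylsilyloxy)tridecanoate, via Grignard reagent 11 (not isolated)
Conditions: 7, Mg turnings, Et2O, 35 °C; then added to CuBr·SMe2 (5 mol %) and 1-[(dimethylamino)(2-diphenylphosphinophenyl)methyl]-2-(diphenylphosphino)ferrocene (Taniaphos, 6 mol %), CH2Cl2, −75 °C; 10 added over 2 h
Reagents that add atoms: magnesium, [Mg] (stays in 11 only)
Why: Copper-catalysed asymmetric allylic alkylation of an (E)-allylic bromide by a primary alkyl Grignard reagent runs SN2' under ferrocenyl diphosphine control, so the C5–C1' bond forms at the γ-carbon on the alkene face chosen by the ligand (5S, independent of remote C5'), a vinyl group is left for step 10, and the methyl ester is too slow to react with RMgBr at −75 °C.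

**Step 7**
Reactants: 12 methyl (5S,10R)-5-ethenyl-10-(triisopropylsilyloxy)tridecanoate
Product: 13 (5S,10R)-5-ethenyl-10-(triisopropylsilyloxy)tridecanoic acid
Conditions: LiOH·H2O (3 equiv), THF/MeOH/H2O, rt; then 1 M HCl to pH 3
Reagents that add atoms: lithium hydroxide, [Li+].[OH-]
Why: Saponification of an unhindered methyl ester by acyl–oxygen cleavage is safe here because the silyl ether resists base and C5 is separated from the carbonyl by three methylene groups and cannot epimerise.

**Step 8**
Reactants: 13 (5S,10R)-5-ethenyl-10-(triisopropylsilyloxy)tridecanoic acid; 14 ethyl L-alaninate hydrochloride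
Product: 15 ethyl N-[(5S,10R)-5-ethenyl-10-(triisopropylsilyloxy)tridecanoyl]-L-alaninate
Conditions: EDC·HCl (1.3 equiv), HOBt (1.3 equiv), i-Pr2NEt (2.6 equiv), CH2Cl2, 0 °C → rt
Reagents that add atoms: none
Why: Carbodiimide/HOBt amide coupling joins the acid to the amino ester under mild conditions, and the configuration of the alanine unit is of no consequence since step 9 flattens that carbon.

**Step 9**
Reactants: 15 ethyl N-[(5S,10R)-5-ethenyl-10-(triisopropylsilyloxy)tridecanoyl]-L-alaninate
Product: 16 5-ethoxy-2-[(4S,9R)-4-ethenyl-9-(triisopropylsilyloxy)dodecyl]-4-methyl-1,3-oxazole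
Conditions: PPh3 (2 equiv), I2 (2 equiv), CH2Cl2, rt; then Et3N (4 equiv); then 15, rt; chromatography on Et3N-deactivated silica
Reagents that add atoms: none
Why: Robinson–Gabriel-type cyclodehydration of an N-acyl-α-amino ester with preformed Ph3PI2 and Et3N removes one molecule of water under non-acidic conditions that spare the alkene and the silyl ether, and the alanine carbon becomes the sp2 C4 of the oxazole (future C2).

**Step 10**
Reactants: 16 5-ethoxy-2-[(4S,9R)-4-ethenyl-9-(triisopropylsilyloxy)dodecyl]-4-methyl-1,3-oxazole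
Product: 19 (5S)-2-methyl-5-[(5R)-5-(triisopropylsilyloxy)octyl]-5,6,7,8-tetrahydroquinolin-3-ol, via oxygen-bridged cycloadduct 17 (not isolated), via hemiketal dihydropyridine 18 (not isolated)
Conditions: CF3CO2H (1.5 equiv), 1,2-dichlorobenzene (0.01 M), Ar, sealed tube, 160 °C; then Et3N (2 equiv), concentrate
Reagents that add atoms: none
Why: Protonation at nitrogen by CF3CO2H makes the 5-ethoxyoxazole an electron-poor 2-azadiene that adds across the unactivated vinyl group in an intramolecular Kondrat'eva (oxazole–olefin Diels–Alder) reaction, oxazole C2 (future C8a) bonding to the internal alkene carbon (C4a) and oxazole C5 (future C3) to the terminal one (C4) to give the 7-oxa-2-azanorbornene 17. Acid opens the C8a–O bond of 17 with loss of H4a to give hemiketal 18, which expels ethanol and tautomerises, so the bridging oxygen ends as the C3 hydroxyl, the oxazole nitrogen as N1 and the 4-methyl group as the C2 methyl of an aromatic ring A. The closest known reactions are the pyridoxine-type syntheses of 2-methylpyridin-3-ols from 5-ethoxy-4-methyloxazole and the thermal or acid-promoted intramolecular oxazole–olefin cycloadditions that give carbocycle-fused pyridines. Ring B closes as a six-membered carbocycle in the fused (type 1) intramolecular mode, the C8–C7–C6–C5 tether joining the diene terminus to the nearer alkene carbon (6-exo with respect to the alkene), and ring A closes as the six-membered ring of the [4+2] itself. No lasting stereocentre is made, since the centres at C3, C4a and C8a of 17 vanish on aromatisation, while C5, allylic before and bound to a β-carbon of the pyridine afterwards, has no acidifying neighbour and should keep its S configuration. The step needs regiocontrol, which the short tether enforces because the bridged alternative is out of reach, and loss of ethanol rather than water, which the acid-labile hemiketal secures, while high dilution suppresses bimolecular addition and the triisopropylsilyl ether keeps the C5' oxygen masked.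

**Step 11**
Reactants: 19 (5S)-2-methyl-5-[(5R)-5-(triisopropylsilyloxy)octyl]-5,6,7,8-tetrahydroquinolin-3-ol
Product: 20 (2S,3S,4aS,5S,8aR)-2-methyl-5-[(5R)-5-(triisopropylsilyloxy)octyl]decahydroquinolin-3-ol
Conditions: H2 (70 bar), 5% Rh/Al2O3, EtOH/AcOH (10:1), 60 °C
Reagents that add atoms: none
Why: Heterogeneous hydrogenation of a pyridine over rhodium delivers all hydrogens from the adsorbed face (syn addition), and because the C5 chain sits pseudoaxial to avoid the peri C4–H it shields one face, so H2, H3, H4a and H8a should enter anti to the chain and cis to H5, giving 2S,3S,4aS,8aR.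

**Step 12**
Reactants: 20 (2S,3S,4aS,5S,8aR)-2-methyl-5-[(5R)-5-(triisopropylsilyloxy)octyl]decahydroquinolin-3-ol
Product: 21 tert-butyl (2S,3S,4aS,5S,8aR)-3-hydroxy-2-methyl-5-[(5R)-5-(triisopropylsilyloxy)octyl]octahydroquinoline-1(2H)-carboxylate
Conditions: Boc2O (2 equiv), MeOH, 50 °C
Reagents that add atoms: di-tert-butyl dicarbonate, CC(C)(C)OC(=O)OC(=O)OC(C)(C)C
Why: N-tert-butoxycarbonylation with Boc2O in the absence of an acylation catalyst is selective for the secondary amine over the secondary alcohol and removes the nucleophilic NH before the Mitsunobu step.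

**Step 13**
Reactants: 21 tert-butyl (2S,3S,4aS,5S,8aR)-3-hydroxy-2-methyl-5-[(5R)-5-(triisopropylsilyloxy)octyl]octahydroquinoline-1(2H)-carboxylate; 22 (2E,4E)-octa-2,4-dienoic acid
Product: 23 tert-butyl (2S,3R,4aS,5S,8aR)-2-methyl-3-[(2E,4E)-octa-2,4-dienoyloxy]-5-[(5R)-5-(triisopropylsilyloxy)octyl]octahydroquinoline-1(2H)-carboxylate
Conditions: 22 (2 equiv), PPh3 (2 equiv), DIAD (2 equiv), PhMe, 0 °C → rt
Reagents that add atoms: none
Why: Mitsunobu esterification proceeds by SN2 displacement of the phosphonium-activated hydroxyl and so turns 3S into 3R, and since A(1,3) strain from N-Boc holds the C2 methyl axial, the C3 oxygen is equatorial, has no antiperiplanar hydrogen for elimination and is open to axial attack by the carboxylate.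

**Step 14**
Reactants: 23 tert-butyl (2S,3R,4aS,5S,8aR)-2-methyl-3-[(2E,4E)-octa-2,4-dienoyloxy]-5-[(5R)-5-(triisopropylsilyloxy)octyl]octahydroquinoline-1(2H)-carboxylate
Product: 24 tert-butyl (2S,3R,4aS,5S,8aR)-5-[(5R)-5-hydroxyoctyl]-2-methyl-3-[(2E,4E)-octa-2,4-dienoyloxy]octahydroquinoline-1(2H)-carboxylate
Conditions: HF·pyridine, pyridine/THF, 0 °C → rt
Reagents that add atoms: none
Why: Fluoride-induced desilylation, driven by the strong Si–F bond, frees the C5' alcohol with retention (the C–O bond is not broken) and leaves the carbamate and the dienoate intact.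

**Step 15**
Reactants: 24 tert-butyl (2S,3R,4aS,5S,8aR)-5-[(5R)-5-hydroxyoctyl]-2-methyl-3-[(2E,4E)-octa-2,4-dienoyloxy]octahydroquinoline-1(2H)-carboxylate
Product: 25 lepadin H, (2S,3R,4aS,5S,8aR)-5-[(5R)-5-hydroxyoctyl]-2-methyldecahydroquinolin-3-yl (2E,4E)-octa-2,4-dienoate
Conditions: CF3CO2H/CH2Cl2 (1:4), 0 °C; then cold sat. aq NaHCO3
Reagents that add atoms: none
Why: Acidolysis of the tert-butyl carbamate (loss of the tert-butyl cation as isobutene, then decarboxylation) frees N1 without touching the dienoate or any stereocentre, and a cold, short bicarbonate work-up keeps the O-acyl group from shifting to nitrogen.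

**Compound list**
1 | (R)-2-propyloxirane | CCC[C@@H]1CO1 | starting material
2 | allylmagnesium bromide | C=CC[Mg]Br | starting material
3 | (4R)-oct-7-en-4-ol | C=CCC[C@H](O)CCC | intermediate
4 | [(4R)-oct-7-en-4-yloxy]triisopropylsilane | C=CCC[C@H](O[Si](C(C)C)(C(C)C)C(C)C)CCC | intermediate
5 | 9-[(5R)-5-(triisopropylsilyloxy)octyl]-9-borabicyclo[3.3.1]nonane | C1CC2CCCC(C1)B2CCCC[C@H](O[Si](C(C)C)(C(C)C)C(C)C)CCC | intermediate
6 | (5R)-5-(triisopropylsilyloxy)octan-1-ol | OCCCC[C@H](O[Si](C(C)C)(C(C)C)C(C)C)CCC | intermediate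
7 | [(4R)-8-bromooctan-4-yloxy]triisopropylsilane | BrCCCC[C@H](O[Si](C(C)C)(C(C)C)C(C)C)CCC | intermediate
8 | methyl hex-5-enoate | C=CCCCC(=O)OC | starting material
9 | (E)-1,4-dibromobut-2-ene | BrC/C=C/CBr | starting material
10 | methyl (E)-7-bromohept-5-enoate | COC(=O)CCC/C=C/CBr | intermediate
11 | (5R)-5-(triisopropylsilyloxy)octylmagnesium bromide | Br[Mg]CCCC[C@H](O[Si](C(C)C)(C(C)C)C(C)C)CCC | intermediate
12 | methyl (5S,10R)-5-ethenyl-10-(triisopropylsilyloxy)tridecanoate | COC(=O)CCC[C@@H](C=C)CCCC[C@H](O[Si](C(C)C)(C(C)C)C(C)C)CCC | intermediate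
13 | (5S,10R)-5-ethenyl-10-(triisopropylsilyloxy)tridecanoic acid | OC(=O)CCC[C@@H](C=C)CCCC[C@H](O[Si](C(C)C)(C(C)C)C(C)C)CCC | intermediate
14 | ethyl L-alaninate hydrochloride | CCOC(=O)[C@H](C)N.Cl | starting material
15 | ethyl N-[(5S,10R)-5-ethenyl-10-(triisopropylsilyloxy)tridecanoyl]-L-alaninate | CCOC(=O)[C@H](C)NC(=O)CCC[C@@H](C=C)CCCC[C@H](O[Si](C(C)C)(C(C)C)C(C)C)CCC | intermediate
16 | 5-ethoxy-2-[(4S,9R)-4-ethenyl-9-(triisopropylsilyloxy)dodecyl]-4-methyl-1,3-oxazole | CCOc1oc(CCC[C@@H](C=C)CCCC[C@H](O[Si](C(C)C)(C(C)C)C(C)C)CCC)nc1C | intermediate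
17 | (5S)-3-ethoxy-3,8a-epoxy-2-methyl-5-[(5R)-5-(triisopropylsilyloxy)octyl]-3,4,4a,5,6,7,8,8a-octahydroquinoline (C3, C4a, C8a transient, left undefined) | CCOC12CC3[C@@H](CCCC[C@H](O[Si](C(C)C)(C(C)C)C(C)C)CCC)CCCC3(O1)N=C2C | intermediate
18 | (5S)-3-ethoxy-2-methyl-5-[(5R)-5-(triisopropylsilyloxy)octyl]-3,4,5,6,7,8-hexahydroquinolin-3-ol (C3 transient, left undefined) | CCOC1(O)CC2=C(CCC[C@@H]2CCCC[C@H](O[Si](C(C)C)(C(C)C)C(C)C)CCC)N=C1C | intermediate
19 | (5S)-2-methyl-5-[(5R)-5-(triisopropylsilyloxy)octyl]-5,6,7,8-tetrahydroquinolin-3-ol | Cc1nc2CCC[C@H](CCCC[C@H](O[Si](C(C)C)(C(C)C)C(C)C)CCC)c2cc1O | intermediate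
20 | (2S,3S,4aS,5S,8aR)-2-methyl-5-[(5R)-5-(triisopropylsilyloxy)octyl]decahydroquinolin-3-ol | O[C@H]1C[C@H]2[C@@H](CCCC[C@H](O[Si](C(C)C)(C(C)C)C(C)C)CCC)CCC[C@H]2N[C@H]1C | intermediate
21 | tert-butyl (2S,3S,4aS,5S,8aR)-3-hydroxy-2-methyl-5-[(5R)-5-(triisopropylsilyloxy)octyl]octahydroquinoline-1(2H)-carboxylate | O[C@H]1C[C@H]2[C@@H](CCCC[C@H](O[Si](C(C)C)(C(C)C)C(C)C)CCC)CCC[C@H]2N(C(=O)OC(C)(C)C)[C@H]1C | intermediate
22 | (2E,4E)-octa-2,4-dienoic acid | CCC/C=C/C=C/C(=O)O | starting material
23 | tert-butyl (2S,3R,4aS,5S,8aR)-2-methyl-3-[(2E,4E)-octa-2,4-dienoyloxy]-5-[(5R)-5-(triisopropylsilyloxy)octyl]octahydroquinoline-1(2H)-carboxylate | CCC/C=C/C=C/C(=O)O[C@@H]1C[C@H]2[C@@H](CCCC[C@H](O[Si](C(C)C)(C(C)C)C(C)C)CCC)CCC[C@H]2N(C(=O)OC(C)(C)C)[C@H]1C | intermediate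
24 | tert-butyl (2S,3R,4aS,5S,8aR)-5-[(5R)-5-hydroxyoctyl]-2-methyl-3-[(2E,4E)-octa-2,4-dienoyloxy]octahydroquinoline-1(2H)-carboxylate | CCC/C=C/C=C/C(=O)O[C@@H]1C[C@H]2[C@@H](CCCC[C@H](O)CCC)CCC[C@H]2N(C(=O)OC(C)(C)C)[C@H]1C | intermediate
25 | lepadin H | CCC/C=C/C=C/C(=O)O[C@@H]1C[C@H]2[C@@H](CCCC[C@H](O)CCC)CCC[C@H]2N[C@H]1C | target

**Step count**
Total: 15 steps. Longest linear sequence: 14 steps (1 → 25 through steps 1–4 and 6–15). Step 5 is a one-step side branch.

**Steps most likely to fail**

Step 10. The unactivated vinyl group may add too slowly. Acid-induced opening of the ethoxyoxazole, migration of the alkene or gradual loss of the silyl group could then win at the temperature required. The fallback sets out from 16 and comes back at 19, and gives the dienophile a traceless activating group. Cross-metathesis of 16 with tert-butyl acrylate (second-generation Grubbs catalyst, CH2Cl2, 40 °C) should give tert-butyl (2E,4S,9R)-4-[3-(5-ethoxy-4-methyl-1,3-oxazol-2-yl)propyl]-9-(triisopropylsilyloxy)dodec-2-enoate F1. CF3CO2H in CH2Cl2 at 0 °C → rt then frees (2E,4S,9R)-4-[3-(5-ethoxy-4-methyl-1,3-oxazol-2-yl)propyl]-9-(triisopropylsilyloxy)dodec-2-enoic acid F2. Warming F2 in toluene (80–110 °C) should bring about the same C4a–C8a and C3–C4 bond formation, now with an electron-poor alkene whose polarity matches the tether. The carboxyl group on C4 leaves as CO2 together with ethanol. This is the decarboxylative Kondrat'eva reaction known for acrylic acid and 5-alkoxyoxazoles, so 19 is reached with C4 unsubstituted.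

Step 11. Face selectivity with respect to C5 may be incomplete. Partly reduced ring A can also tautomerise from enol to ketone, which erodes the syn relationship at C3 and opens the way to C–O hydrogenolysis. The fallback sets out from 19 and comes back at 21, and takes C3 out of the hands of the hydrogenation. The reduction is then asked only for the cis ring fusion and C2. The crude amino alcohol, whatever its composition at C3, is treated with Boc2O to give the C3-epimeric tert-butyl (2S,4aS,5S,8aR)-3-hydroxy-2-methyl-5-[(5R)-5-(triisopropylsilyloxy)octyl]octahydroquinoline-1(2H)-carboxylate F3. Oxidation with Dess–Martin periodinane in CH2Cl2 gives tert-butyl (2S,4aS,5S,8aR)-2-methyl-3-oxo-5-[(5R)-5-(triisopropylsilyloxy)octyl]octahydroquinoline-1(2H)-carboxylate F4, in which A(1,3) strain keeps the C2 methyl axial. Reduction with NaBH4 in MeOH at −20 °C should proceed by axial hydride attack on the face away from that methyl and return the equatorial 3S alcohol 21.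

Step 13. Displacement at the hindered secondary carbinol may be slow with a weakly acidic dienoic acid, so that acylation with retention or elimination competes. The fallback sets out from 21 and comes back at 23, and separates inversion from acylation. Mitsunobu reaction with the more acidic 4-nitrobenzoic acid (PPh3, DIAD, PhMe) should give tert-butyl (2S,3R,4aS,5S,8aR)-2-methyl-3-(4-nitrobenzoyloxy)-5-[(5R)-5-(triisopropylsilyloxy)octyl]octahydroquinoline-1(2H)-carboxylate F5. Methanolysis (K2CO3, MeOH, rt) gives tert-butyl (2S,3R,4aS,5S,8aR)-3-hydroxy-2-methyl-5-[(5R)-5-(triisopropylsilyloxy)octyl]octahydroquinoline-1(2H)-carboxylate F6. Steglich esterification of F6 with 22 (EDC·HCl, DMAP, CH2Cl2) proceeds with retention and gives 23.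

**Further compounds**
F1 | step 10 | tert-butyl (2E,4S,9R)-4-[3-(5-ethoxy-4-methyl-1,3-oxazol-2-yl)propyl]-9-(triisopropylsilyloxy)dodec-2-enoate | CCOc1oc(CCC[C@@H](/C=C/C(=O)OC(C)(C)C)CCCC[C@H](O[Si](C(C)C)(C(C)C)C(C)C)CCC)nc1C
F2 | step 10 | (2E,4S,9R)-4-[3-(5-ethoxy-4-methyl-1,3-oxazol-2-yl)propyl]-9-(triisopropylsilyloxy)dodec-2-enoic acid | CCOc1oc(CCC[C@@H](/C=C/C(=O)O)CCCC[C@H](O[Si](C(C)C)(C(C)C)C(C)C)CCC)nc1C
F3 | step 11 | tert-butyl (2S,4aS,5S,8aR)-3-hydroxy-2-methyl-5-[(5R)-5-(triisopropylsilyloxy)octyl]octahydroquinoline-1(2H)-carboxylate, mixture at C3 | OC1C[C@H]2[C@@H](CCCC[C@H](O[Si](C(C)C)(C(C)C)C(C)C)CCC)CCC[C@H]2N(C(=O)OC(C)(C)C)[C@H]1C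
F4 | step 11 | tert-butyl (2S,4aS,5S,8aR)-2-methyl-3-oxo-5-[(5R)-5-(triisopropylsilyloxy)octyl]octahydroquinoline-1(2H)-carboxylate | O=C1C[C@H]2[C@@H](CCCC[C@H](O[Si](C(C)C)(C(C)C)C(C)C)CCC)CCC[C@H]2N(C(=O)OC(C)(C)C)[C@H]1C
F5 | step 13 | tert-butyl (2S,3R,4aS,5S,8aR)-2-methyl-3-(4-nitrobenzoyloxy)-5-[(5R)-5-(triisopropylsilyloxy)octyl]octahydroquinoline-1(2H)-carboxylate | O=C(O[C@@H]1C[C@H]2[C@@H](CCCC[C@H](O[Si](C(C)C)(C(C)C)C(C)C)CCC)CCC[C@H]2N(C(=O)OC(C)(C)C)[C@H]1C)c1ccc(cc1)[N+](=O)[O-]
F6 | step 13 | tert-butyl (2S,3R,4aS,5S,8aR)-3-hydroxy-2-methyl-5-[(5R)-5-(triisopropylsilyloxy)octyl]octahydroquinoline-1(2H)-carboxylate | O[C@@H]1C[C@H]2[C@@H](CCCC[C@H](O[Si](C(C)C)(C(C)C)C(C)C)CCC)CCC[C@H]2N(C(=O)OC(C)(C)C)[C@H]1C
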